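The numbers of this flask come from no measurement; no experiment stands behind them.

Slowness is what I reckon with here, so I count how many lifetimes of the reaction fit into the run.

all flasks: G 11 mol%; time 8.0 d
- Saturday's: Q 0.50 M (fed, over 3.0 d); Z 1.00 equiv; all else is in the flask from the start; the feed brings no volume worth counting
- Thursday's: Q 0.50 M; Z 1.00 equiv (fed, over 3.0 d); all else is in the flask from the start; the feed brings no volume worth counting
- Sunday's: Q 0.50 M; Z 1.00 equiv; everything together at the start
- Monday's: Q 0.50 M (in portions, 4, over 3.0 d); Z 1.00 equiv; first portion at the start, last at 3.0 d

    Q + Z + G → Q.Z + G, rate k1*[Q]*[Z]*[G]/(1 + ([Q]/sat1)) (sat1 = 0.0715 M, k1 = 3.33 M⁻² h⁻¹)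
    G → J (k2 = 0.00125 h⁻¹)

* the flask with the highest amount of Q.Z, in percent of the Q charged ("all alike" if they lie within 1.5 percentage points) (Saturday's / Thursday's / Sunday's / Monday's / all alike)
* final Q.Z, as a percentage of the Q charged, in Saturday's
* final Q.Z, as a percentage of the Q charged, in Thursday's
* final Q.Z, as a percentage of the Q charged, in Sunday's
* final Q.Z, as a percentage of the Q charged, in Monday's

I compare Sunday's flask with Thursday's, which has the same charges but feeds Z. The Q charged stands at 6.99 times the constant sat, so at the start of Sunday's flask the denominator of the rate law nearly cancels Q. While that lasts, Z falls pseudo-first-order, with a lifetime of 3.18 d. I call this the saturated lifetime: one over the product of the rate constant, the catalyst charged and sat. G fades to J with a lifetime of 33.3 d, and counting that fade, Sunday's 8.0 d holds 2.24 saturated lifetimes.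

Integrating the rate law with Q and Z equal, the lifetimes spent are the logarithm of start over remainder, plus sat times the difference of the reciprocal concentrations, remainder less start. With 0.143 as sat over the start, one correction from a guess gives 19.4% of Q left in Sunday's, so I commit to 80.6% of Q.Z.

In Thursday's flask, Z arrives on average 1.50 d late, and that delay is half a saturated lifetime. I therefore take Thursday's count as 1.76. The same rule leaves 25.8% of Q, which gives 74.2% of Q.Z, so by my reckoning Thursday's ends 6.4 percentage points lower than Sunday's.

The forecast names Sunday's, with 80.6% there, 77.8% in Saturday's, 74% in Thursday's and 77.9% in Monday's, on the ground that “the slow feeds therefore just waste early contact time”. My figure for Sunday's flask is the same as the forecast's, and my 74.2% for Thursday's differs from its 74%.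

The run puts Sunday's highest at 80.6%, with 77.9% in Monday's, 77.6% in Saturday's and 73.9% in Thursday's. Left for 80.0 d, Thursday's reaches 97.4% and Sunday's 97.6%, a gap smaller than the margin of 1.5 points. With 3.18 d, that long Thursday's run holds 9.05 lifetimes after the mean delay of the feed, and the 2.59% of Q standing there corresponds to 9.03.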